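**Plan**
- Retrosynthesis: the 1(10)-epoxide and the two ester groups are removed first. The C11–C12 and C6–C7 bonds are then cut together, with the lactone C–O bond that follows them in the same operation. This opens both the lactone and the ten-membered ring to an acyclic allenyl (Z)-enal plus a one-carbon alkoxycarbonyl unit. The chain is cut further at C3–C4, C1–C2, C10–C14, C11–C13 and C8–C9.
- Forward: propargylation sets C8, carboalumination/epoxide opening builds the E-C1=C10 alkene, Crabbé homologation gives the allene, a Nozaki–Hiyama–Kishi coupling adds the Z-C4=C5 unit, and oxidation gives the enal. One nickel-mediated step then closes the carbocycle and the lactone; the esters and the epoxide follow.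
- Enabling feature: the α-methylene-γ-butyrolactone (O6–C6–C7–C11(=C13)–C12) shares its C6–C7 bond with the ten-membered ring. C7–C11=C13 is the imprint of a terminal allene and C6–O that of an enal carbonyl. Placing an alkoxycarbonyl carbon (C12) on the central allene carbon C11 therefore creates an allylmetal at C7 that closes both rings on C6.
- Stereochemistry: C8 and C3 are each set by an asymmetric catalyst or ligand. C7 and C6 are relayed from C8 in the key step. C1/C10 come from peripheral attack on the macrocycle. The epoxy acid comes from a Sharpless epoxidation.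

Key step: step 12

Remark: locants C1–C15 are germacrane locants (C12 lactone carbonyl, C13 exocyclic methylene, C14 on C10, C15 on C4). The catalyst and ligand enantiomers in steps 1 and 9 are those expected to give the stated configurations.

**Step 1**
Reactants: 1 3-(trimethylsilyl)prop-2-ynal; 2 allenylboronic acid pinacol ester
Product: 3 (R)-1-(trimethylsilyl)hexa-1,5-diyn-3-ol
Conditions: (R)-TRIP phosphoric acid (5 mol%), 4 Å MS, toluene, −20 °C
Reagents that add atoms: none
Why: Chiral phosphoric acid-catalysed allenylboration (carbonyl propargylation) through a six-membered chair in which the catalyst binds the boronate oxygen and the formyl hydrogen, so that SE2′ transfer to one aldehyde face should set C8 as R.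

**Step 2**
Reactants: 3 (R)-1-(trimethylsilyl)hexa-1,5-diyn-3-ol
Product: 4 (R)-tert-butyldimethyl{[1-(trimethylsilyl)hexa-1,5-diyn-3-yl]oxy}silane
Conditions: TBSCl, imidazole, DMF, rt
Reagents that add atoms: tert-butyldimethylsilyl chloride CC(C)(C)[Si](C)(C)Cl
Why: Standard silylation of a secondary propargylic alcohol, with no effect on the stereocentre.

**Step 3**
Reactants: 4 (R)-tert-butyldimethyl{[1-(trimethylsilyl)hexa-1,5-diyn-3-yl]oxy}silane
Product: 6 (R,E)-6-[(tert-butyldimethylsilyl)oxy]-4-methyl-8-(trimethylsilyl)oct-3-en-7-yn-1-ol, via alkenylalane 5 (not isolated)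
Conditions: Me3Al, Cp2ZrCl2 (0.2 equiv), CH2Cl2, 0 °C to rt; then n-BuLi, hexane/THF, −30 °C; ethylene oxide, −30 to 0 °C; aq. Rochelle salt
Reagents that add atoms: trimethylaluminium C[Al](C)C; ethylene oxide C1CO1
Why: Zirconium-catalysed (Negishi) carboalumination adds Me–Al syn across the terminal alkyne only (the silylalkyne is inert), and the derived alanate opens ethylene oxide with retention, so the E-trisubstituted C1=C10 alkene should form with C14 and C2–C3 in place.

**Step 4**
Reactants: 6 (R,E)-6-[(tert-butyldimethylsilyl)oxy]-4-methyl-8-(trimethylsilyl)oct-3-en-7-yn-1-ol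
Product: 7 (R,E)-6-[(tert-butyldimethylsilyl)oxy]-4-methyloct-3-en-7-yn-1-ol
Conditions: K2CO3 (cat.), MeOH, rt
Reagents that add atoms: none
Why: Methanolysis of the alkynyl C–Si bond (protodesilylation) leaves the TBS ether untouched.

**Step 5**
Reactants: 7 (R,E)-6-[(tert-butyldimethylsilyl)oxy]-4-methyloct-3-en-7-yn-1-ol
Product: 9 (R,E)-6-[(tert-butyldimethylsilyl)oxy]-4-methylnona-3,7,8-trien-1-ol, via propargylic amine 8 (not isolated)
Conditions: (CH2O)n, CuI (0.5 equiv), Cy2NH, dioxane, reflux
Reagents that add atoms: paraformaldehyde (as formaldehyde) C=O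
Why: Crabbé homologation, in which the Mannich base of the terminal alkyne undergoes copper-mediated 1,5-hydride transfer and loss of imine to give the terminal allene (C13 added) without touching C8.

**Step 6**
Reactants: 9 (R,E)-6-[(tert-butyldimethylsilyl)oxy]-4-methylnona-3,7,8-trien-1-ol
Product: 10 (R,E)-6-[(tert-butyldimethylsilyl)oxy]-4-methylnona-3,7,8-trienal
Conditions: Dess–Martin periodinane, NaHCO3, CH2Cl2, 0 °C; used crude
Reagents that add atoms: none
Why: Buffered Dess–Martin oxidation should give the β,γ-unsaturated aldehyde without migration of the alkene when it is used at once.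

**Step 7**
Reactants: 11 but-2-yn-1-ol
Product: 13 (Z)-3-iodobut-2-en-1-ol, via cyclic alkenylaluminate 12 (not isolated)
Conditions: Red-Al, THF, 0 °C to rt; then I2, −78 °C
Reagents that add atoms: iodine II
Why: Hydroxyl-directed trans-hydroalumination places aluminium on C3 cis to the CH2O group, and iodinolysis with retention gives the Z-iodide that carries the future 4Z geometry.

**Step 8**
Reactants: 13 (Z)-3-iodobut-2-en-1-ol
Product: 14 (Z)-triethyl[(3-iodobut-2-en-1-yl)oxy]silane
Conditions: TESCl, imidazole, CH2Cl2, 0 °C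
Reagents that add atoms: chlorotriethylsilane CC[Si](CC)(CC)Cl
Why: Standard silylation of a primary allylic alcohol.

**Step 9**
Reactants: 10 (R,E)-6-[(tert-butyldimethylsilyl)oxy]-4-methylnona-3,7,8-trienal; 14 (Z)-triethyl[(3-iodobut-2-en-1-yl)oxy]silane
Product: 15 (2Z,4S,6E,9R)-9-[(tert-butyldimethylsilyl)oxy]-3,7-dimethyl-1-[(triethylsilyl)oxy]dodeca-2,6,10,11-tetraen-4-ol
Conditions: CrCl2 (4 equiv), NiCl2 (2 mol%), chiral oxazoline–sulfonamide ligand, Et3N, THF, rt
Reagents that add atoms: none
Why: Asymmetric Nozaki–Hiyama–Kishi coupling, in which the alkenylchromium formed with retention of the Z geometry adds to the aldehyde and the chiral ligand on chromium should set the C3 carbinol (4S here) under reagent control.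

**Step 10**
Reactants: 15 (2Z,4S,6E,9R)-9-[(tert-butyldimethylsilyl)oxy]-3,7-dimethyl-1-[(triethylsilyl)oxy]dodeca-2,6,10,11-tetraen-4-ol
Product: 16 (2Z,4S,6E,9R)-9-[(tert-butyldimethylsilyl)oxy]-3,7-dimethyl-1,4-bis[(triethylsilyl)oxy]dodeca-2,6,10,11-tetraene
Conditions: TESCl, imidazole, DMAP (cat.), CH2Cl2, rt
Reagents that add atoms: chlorotriethylsilane CC[Si](CC)(CC)Cl
Why: Silylation gives a C3 protecting group that can later be removed in the presence of the C8 TBS ether and that cannot ionise to an allyl complex in step 12.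

**Step 11**
Reactants: 16 (2Z,4S,6E,9R)-9-[(tert-butyldimethylsilyl)oxy]-3,7-dimethyl-1,4-bis[(triethylsilyl)oxy]dodeca-2,6,10,11-tetraene
Product: 17 (2Z,4S,6E,9R)-9-[(tert-butyldimethylsilyl)oxy]-3,7-dimethyl-4-[(triethylsilyl)oxy]dodeca-2,6,10,11-tetraenal
Conditions: (COCl)2, DMSO, CH2Cl2, −78 to −30 °C; Et3N
Reagents that add atoms: none
Why: Under Swern conditions a primary triethylsilyl ether is oxidised directly to the aldehyde while secondary TES and TBS ethers survive, and the low temperature should keep the Z-enal geometry.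

**Step 12**
Reactants: 17 (2Z,4S,6E,9R)-9-[(tert-butyldimethylsilyl)oxy]-3,7-dimethyl-4-[(triethylsilyl)oxy]dodeca-2,6,10,11-tetraenal
Product: 20 (3S,6R,7S,8R,1(10)E,4Z)-8-[(tert-butyldimethylsilyl)oxy]-3-[(triethylsilyl)oxy]germacra-1(10),4,11(13)-trien-12,6-olide, via allylnickel chloride 18 (not isolated), via hydroxy ester 19 (not isolated)
Conditions: ClCO2Me (2 equiv), Ni(cod)2 (1.5 equiv), THF, −40 °C, 15 min; then 17 by syringe pump, THF–DMF 1:1, −40 to 45 °C, 2 mM; aq. NH4Cl
Reagents that add atoms: methyl chloroformate COC(=O)Cl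
Why: Proposed new method: oxidative addition of methyl chloroformate to Ni(0) gives a methoxycarbonylnickel(II) chloride that transfers its acyl group to the central allene carbon C11 of 17 (acylmetalation, new C11–C12 bond) to give the 2-(methoxycarbonyl)allylnickel chloride 18, which, like the known π-(2-alkoxycarbonylallyl)nickel halides, adds through its substituted terminus C7 to the tethered aldehyde C6 in a six-membered chair transition state (new C6–C7 bond) before the nickel alkoxide of 19 expels methoxide to close the lactone. The closest known reaction types are the lactone annulation of 2-(alkoxycarbonyl)allylnickel, -zinc, -chromium or -indium halides with aldehydes, including its ring-forming intramolecular Barbier form used for carbocycle-fused α-methylene lactones and ten-membered germacranolides, and the three-component coupling of acyl- or arylmetal halides with allenes and aldehydes through 2-substituted allylmetals; new is only that the allylnickel is made from an allene and a chloroformate, so that C12 arrives in the ring-closing operation. The carbocycle closes in a 10-exo-trig carbonyl allylation (SE2′ at C7) and the lactone in a 5-exo-trig acyl substitution by O6 at C12. C7 is controlled by C8 (the aldehyde should approach the allyl terminus anti to the C8 silyloxy group, Felkin–Anh-type 1,2-induction) and C6 by the chair in which the ring chains at C5 and C8 are both pseudo-equatorial, which gives the anti adduct and hence the trans-fused lactone (6R,7R in the descriptors of the target). The step needs (i) acylnickelation of the allene and not of the enal or the trisubstituted alkenes, secured by the higher insertion reactivity of the 1,2-diene and by pre-forming the Ni(II) species so that free Ni(0) does not meet the enal, (ii) branched attack at C7 and not linear attack at C13, which is the usual regiochemistry of allylnickel additions to C=O and is favoured by the ten- over the twelve-membered ring, and (iii) survival of the 4Z enal and both silyl ethers, secured by the neutral, non-basic medium.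

**Step 13**
Reactants: 20 (3S,6R,7S,8R,1(10)E,4Z)-8-[(tert-butyldimethylsilyl)oxy]-3-[(triethylsilyl)oxy]germacra-1(10),4,11(13)-trien-12,6-olide
Product: 21 (3S,6R,7S,8R,1(10)E,4Z)-8-[(tert-butyldimethylsilyl)oxy]-3-hydroxygermacra-1(10),4,11(13)-trien-12,6-olide
Conditions: PPTS (cat.), MeOH/CH2Cl2, 0 °C
Reagents that add atoms: none
Why: Mild acid-catalysed methanolysis removes the secondary TES ether selectively over the secondary TBS ether.

**Step 14**
Reactants: 21 (3S,6R,7S,8R,1(10)E,4Z)-8-[(tert-butyldimethylsilyl)oxy]-3-hydroxygermacra-1(10),4,11(13)-trien-12,6-olide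
Product: 22 (3S,6R,7S,8R,1(10)E,4Z)-8-[(tert-butyldimethylsilyl)oxy]-3-(isobutyryloxy)germacra-1(10),4,11(13)-trien-12,6-olide
Conditions: (i-PrCO)2O, Et3N, DMAP (cat.), CH2Cl2, 0 °C
Reagents that add atoms: isobutyric anhydride CC(C)C(=O)OC(=O)C(C)C
Why: DMAP-catalysed acylation of the allylic secondary alcohol with retention at C3.

**Step 15**
Reactants: 22 (3S,6R,7S,8R,1(10)E,4Z)-8-[(tert-butyldimethylsilyl)oxy]-3-(isobutyryloxy)germacra-1(10),4,11(13)-trien-12,6-olide
Product: 23 (3S,6R,7R,8R,1(10)E,4Z)-8-hydroxy-3-(isobutyryloxy)germacra-1(10),4,11(13)-trien-12,6-olide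
Conditions: HF·pyridine, pyridine/THF, 0 °C to rt
Reagents that add atoms: none
Why: Fluoride-mediated desilylation in an acidic buffer should free the C8 hydroxyl without base-induced acyl migration or relactonisation to the 8,12-olide.

**Step 16**
Reactants: 24 methyl angelate [methyl (Z)-2-methylbut-2-enoate]
Product: 25 (Z)-2-methylbut-2-en-1-ol
Conditions: DIBAL-H (2.2 equiv), CH2Cl2, −78 °C; aq. Rochelle salt
Reagents that add atoms: none
Why: 1,2-Reduction of the enoate by DIBAL at low temperature keeps the Z alkene geometry.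

**Step 17**
Reactants: 25 (Z)-2-methylbut-2-en-1-ol
Product: 26 [(2R,3S)-2,3-dimethyloxiran-2-yl]methanol
Conditions: Ti(Oi-Pr)4 (10 mol%), D-(−)-diethyl tartrate (12 mol%), t-BuOOH, 4 Å MS, CH2Cl2, −20 °C
Reagents that add atoms: tert-butyl hydroperoxide CC(C)(C)OO
Why: Sharpless asymmetric epoxidation, in which the D-tartrate catalyst delivers oxygen to the face that gives the (2R,3S)-epoxy alcohol and so sets both epoxide centres of the acyl side chain.

**Step 18**
Reactants: 26 [(2R,3S)-2,3-dimethyloxiran-2-yl]methanol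
Product: 27 (2S,3S)-2,3-dimethyloxirane-2-carboxylic acid
Conditions: RuCl3·xH2O (2 mol%), NaIO4, CCl4/MeCN/H2O, rt
Reagents that add atoms: sodium periodate [Na+].[O-]I(=O)(=O)=O; water O
Why: Ruthenium tetroxide oxidation of the primary alcohol to the acid leaves the epoxide and its two stereocentres unchanged (the descriptor at C2 changes only by priority).

**Step 19**
Reactants: 23 (3S,6R,7R,8R,1(10)E,4Z)-8-hydroxy-3-(isobutyryloxy)germacra-1(10),4,11(13)-trien-12,6-olide; 27 (2S,3S)-2,3-dimethyloxirane-2-carboxylic acid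
Product: 29 (3S,6R,7R,8R,1(10)E,4Z)-8-{[(2S,3S)-2,3-dimethyloxirane-2-carbonyl]oxy}-3-(isobutyryloxy)germacra-1(10),4,11(13)-trien-12,6-olide, via mixed anhydride 28 (not isolated)
Conditions: 27, 2,4,6-trichlorobenzoyl chloride, Et3N, THF, rt; then 23, DMAP, toluene, rt
Reagents that add atoms: none
Why: Yamaguchi esterification activates the hindered α-quaternary epoxy acid as a mixed anhydride that acylates the C8 alcohol with retention at all centres.

**Step 20**
Reactants: 29 (3S,6R,7R,8R,1(10)E,4Z)-8-{[(2S,3S)-2,3-dimethyloxirane-2-carbonyl]oxy}-3-(isobutyryloxy)germacra-1(10),4,11(13)-trien-12,6-olide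
Product: 30 CNP0117882.1, the (1R,3S,6R,7R,8R,10R)-1,10-epoxide of 29
Conditions: mCPBA (1.1 equiv), NaHCO3, CH2Cl2, −20 to 0 °C
Reagents that add atoms: meta-chloroperoxybenzoic acid OOC(=O)c1cccc(Cl)c1
Why: Prilezhaev epoxidation should take place only at the electron-rich E-C1=C10 alkene (C4=C5 is deactivated by two allylic acyloxy groups and C11=C13 is conjugated), with stereospecific syn addition from the exposed outer face of the ten-membered ring to give the trans-(1R,10R)-epoxide.

**Compound list**
1 | 3-(trimethylsilyl)prop-2-ynal | C[Si](C)(C)C#CC=O | starting material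
2 | allenylboronic acid pinacol ester | C=C=CB1OC(C)(C)C(C)(C)O1 | starting material
3 | (R)-1-(trimethylsilyl)hexa-1,5-diyn-3-ol | C#CC[C@@H](O)C#C[Si](C)(C)C | intermediate
4 | (R)-tert-butyldimethyl{[1-(trimethylsilyl)hexa-1,5-diyn-3-yl]oxy}silane | C#CC[C@@H](O[Si](C)(C)C(C)(C)C)C#C[Si](C)(C)C | intermediate
5 | (E)-alkenyldimethylalane from 4 (AlMe2 on C1, methyl on C10, cis to each other) | C[Al](C)/C=C(\C)C[C@@H](O[Si](C)(C)C(C)(C)C)C#C[Si](C)(C)C | intermediate
6 | (R,E)-6-[(tert-butyldimethylsilyl)oxy]-4-methyl-8-(trimethylsilyl)oct-3-en-7-yn-1-ol | OCC/C=C(\C)C[C@@H](O[Si](C)(C)C(C)(C)C)C#C[Si](C)(C)C | intermediate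
7 | (R,E)-6-[(tert-butyldimethylsilyl)oxy]-4-methyloct-3-en-7-yn-1-ol | OCC/C=C(\C)C[C@@H](O[Si](C)(C)C(C)(C)C)C#C | intermediate
8 | (R,E)-6-[(tert-butyldimethylsilyl)oxy]-9-(dicyclohexylamino)-4-methylnon-3-en-7-yn-1-ol | OCC/C=C(\C)C[C@@H](O[Si](C)(C)C(C)(C)C)C#CCN(C1CCCCC1)C1CCCCC1 | intermediate
9 | (R,E)-6-[(tert-butyldimethylsilyl)oxy]-4-methylnona-3,7,8-trien-1-ol | OCC/C=C(\C)C[C@@H](O[Si](C)(C)C(C)(C)C)C=C=C | intermediate
10 | (R,E)-6-[(tert-butyldimethylsilyl)oxy]-4-methylnona-3,7,8-trienal | O=CC/C=C(\C)C[C@@H](O[Si](C)(C)C(C)(C)C)C=C=C | intermediate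
11 | but-2-yn-1-ol | CC#CCO | starting material
12 | sodium cyclic alkenylaluminate from 11 and Red-Al (five-membered C–Al–O ring, two 2-methoxyethoxy groups on Al) | CC1=CCO[Al-]1(OCCOC)OCCOC.[Na+] | intermediate
13 | (Z)-3-iodobut-2-en-1-ol | C/C(I)=C/CO | intermediate
14 | (Z)-triethyl[(3-iodobut-2-en-1-yl)oxy]silane | C/C(I)=C/CO[Si](CC)(CC)CC | intermediate
15 | (2Z,4S,6E,9R)-9-[(tert-butyldimethylsilyl)oxy]-3,7-dimethyl-1-[(triethylsilyl)oxy]dodeca-2,6,10,11-tetraen-4-ol | CC[Si](CC)(CC)OC/C=C(/C)[C@@H](O)C/C=C(\C)C[C@@H](O[Si](C)(C)C(C)(C)C)C=C=C | intermediate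
16 | (2Z,4S,6E,9R)-9-[(tert-butyldimethylsilyl)oxy]-3,7-dimethyl-1,4-bis[(triethylsilyl)oxy]dodeca-2,6,10,11-tetraene | CC[Si](CC)(CC)OC/C=C(/C)[C@@H](O[Si](CC)(CC)CC)C/C=C(\C)C[C@@H](O[Si](C)(C)C(C)(C)C)C=C=C | intermediate
17 | (2Z,4S,6E,9R)-9-[(tert-butyldimethylsilyl)oxy]-3,7-dimethyl-4-[(triethylsilyl)oxy]dodeca-2,6,10,11-tetraenal | O=C/C=C(/C)[C@@H](O[Si](CC)(CC)CC)C/C=C(\C)C[C@@H](O[Si](C)(C)C(C)(C)C)C=C=C | intermediate
18 | 2-(methoxycarbonyl)allylnickel chloride from 17 (drawn as the C13-bound σ-allyl form; CO2Me on C11) | O=C/C=C(/C)[C@@H](O[Si](CC)(CC)CC)C/C=C(\C)C[C@@H](O[Si](C)(C)C(C)(C)C)C=C(C[Ni]Cl)C(=O)OC | intermediate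
19 | ten-membered hydroxy ester, the seco form of 20 (free 6-OH, methyl ester at C12; 3S,6R,7S,8R) | C=C(C(=O)OC)[C@H]1[C@H](O)/C=C(/C)[C@@H](O[Si](CC)(CC)CC)C/C=C(\C)C[C@H]1O[Si](C)(C)C(C)(C)C | intermediate
20 | (3S,6R,7S,8R,1(10)E,4Z)-8-[(tert-butyldimethylsilyl)oxy]-3-[(triethylsilyl)oxy]germacra-1(10),4,11(13)-trien-12,6-olide | C=C1C(=O)O[C@@H]2/C=C(/C)[C@@H](O[Si](CC)(CC)CC)C/C=C(\C)C[C@@H](O[Si](C)(C)C(C)(C)C)[C@@H]12 | intermediate
21 | (3S,6R,7S,8R,1(10)E,4Z)-8-[(tert-butyldimethylsilyl)oxy]-3-hydroxygermacra-1(10),4,11(13)-trien-12,6-olide | C=C1C(=O)O[C@@H]2/C=C(/C)[C@@H](O)C/C=C(\C)C[C@@H](O[Si](C)(C)C(C)(C)C)[C@@H]12 | intermediate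
22 | (3S,6R,7S,8R,1(10)E,4Z)-8-[(tert-butyldimethylsilyl)oxy]-3-(isobutyryloxy)germacra-1(10),4,11(13)-trien-12,6-olide | C=C1C(=O)O[C@@H]2/C=C(/C)[C@@H](OC(=O)C(C)C)C/C=C(\C)C[C@@H](O[Si](C)(C)C(C)(C)C)[C@@H]12 | intermediate
23 | (3S,6R,7R,8R,1(10)E,4Z)-8-hydroxy-3-(isobutyryloxy)germacra-1(10),4,11(13)-trien-12,6-olide | C=C1C(=O)O[C@@H]2/C=C(/C)[C@@H](OC(=O)C(C)C)C/C=C(\C)C[C@@H](O)[C@@H]12 | intermediate
24 | methyl angelate, methyl (Z)-2-methylbut-2-enoate | C/C=C(/C)C(=O)OC | starting material
25 | (Z)-2-methylbut-2-en-1-ol | C/C=C(/C)CO | intermediate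
26 | [(2R,3S)-2,3-dimethyloxiran-2-yl]methanol | OC[C@@]1(C)O[C@H]1C | intermediate
27 | (2S,3S)-2,3-dimethyloxirane-2-carboxylic acid | OC(=O)[C@@]1(C)O[C@H]1C | intermediate
28 | (2S,3S)-2,3-dimethyloxirane-2-carboxylic 2,4,6-trichlorobenzoic anhydride | O=C(OC(=O)[C@@]1(C)O[C@H]1C)c1c(Cl)cc(Cl)cc1Cl | intermediate
29 | (3S,6R,7R,8R,1(10)E,4Z)-8-{[(2S,3S)-2,3-dimethyloxirane-2-carbonyl]oxy}-3-(isobutyryloxy)germacra-1(10),4,11(13)-trien-12,6-olide | C=C1C(=O)O[C@@H]2/C=C(/C)[C@@H](OC(=O)C(C)C)C/C=C(\C)C[C@@H](OC(=O)[C@@]3(C)O[C@H]3C)[C@@H]12 | intermediate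
30 | CNP0117882.1, (1R,3S,6R,7R,8R,10R,4Z)-1,10-epoxy-8-{[(2S,3S)-2,3-dimethyloxirane-2-carbonyl]oxy}-3-(isobutyryloxy)germacra-4,11(13)-dien-12,6-olide | C=C1C(=O)O[C@@H]2/C=C(/C)[C@@H](OC(=O)C(C)C)C[C@H]3O[C@]3(C)C[C@@H](OC(=O)[C@@]3(C)O[C@H]3C)[C@@H]12 | target

**Step count**
Total: 20 steps. Longest linear sequence: 15 steps (1–6, 9–15, 19, 20).

**Steps most likely to fail**

Step 12 (proposed new method). Possible failure processes are decarbonylation of the methoxycarbonylnickel species before it meets the allene, protonation or β-silyloxy elimination of the allylnickel before the slow ten-membered ring closure, and ring closure with the wrong relative configuration at C6/C7 or C7/C8. The fallback sets out from 17 and comes back at 20. It is the allenic hetero-Pauson–Khand cyclocarbonylation, the known [2+2+1] reaction of allenyl aldehydes with CO that gives α-methylene-γ-butyrolactones (Mo(CO)6, DMSO, toluene, 100 °C, high dilution). An oxametallacycle forms from the C6=O and C7=C11 π bonds, CO is inserted as C12 and reductive elimination closes the lactone, so neither a chloroformate nor an allylmetal is involved. No new compound is isolated on the way (F0).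

Step 9. Possible failure processes are weak ligand-controlled facial selectivity at the new carbinol, which gets no help from the remote C9 centre, and migration of the β,γ-double bond of the aldehyde before coupling. The fallback sets out from 10 and 14 and comes back at 15. An achiral Nozaki–Hiyama–Kishi coupling (CrCl2, NiCl2 cat., DMSO) gives the C4-epimeric alcohol mixture F1. Dess–Martin oxidation gives the (2Z,6E,9R)-enone F2. Corey–Bakshi–Shibata reduction with the (R)-methyl oxazaborolidine and BH3·SMe2, with the α-methylalkenyl group acting as the large substituent, should then give 15.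

Step 20. Possible failure processes are attack of the peracid on the wrong face of the macrocyclic alkene and acid-induced transannular opening of the new epoxide. The fallback sets out from 29 and comes back at 30. It replaces conformational control by reagent control: a Shi asymmetric epoxidation with the fructose-derived ketone or its enantiomer (Oxone, K2CO3 buffer, MeCN/dimethoxymethane–water, 0 °C). The chiral dioxirane selects the face of the isolated E-trisubstituted alkene, either face is available, and the medium is buffered and non-acidic. No new compound is made (F0).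

**Further compounds**
F0 | step 12 | none | none
F1 | step 9 | (2Z,6E,9R)-9-[(tert-butyldimethylsilyl)oxy]-3,7-dimethyl-1-[(triethylsilyl)oxy]dodeca-2,6,10,11-tetraen-4-ol, mixture of C4 epimers | CC[Si](CC)(CC)OC/C=C(/C)C(O)C/C=C(\C)C[C@@H](O[Si](C)(C)C(C)(C)C)C=C=C
F2 | step 9 | (2Z,6E,9R)-9-[(tert-butyldimethylsilyl)oxy]-3,7-dimethyl-1-[(triethylsilyl)oxy]dodeca-2,6,10,11-tetraen-4-one | CC[Si](CC)(CC)OC/C=C(/C)C(=O)C/C=C(\C)C[C@@H](O[Si](C)(C)C(C)(C)C)C=C=C
F0 | step 20 | none | none
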